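## Retrosynthetic overview

1. Atom labels follow the diterpene chain: C1 = CH2OAc, C6 = CHOH, C7 = quaternary ring carbon, C10=C11 = ring alkene, C20 = lactone C=O. The only ring, the seven-membered lactone (ring A), is closed last: the C7–O bond forms by stereoinvertive opening of a (6R,7R)-epoxide by the C20 carboxyl group, which is made in the same flask by Pd-catalysed carbonylation of a (Z)-alkenyl iodide (C11–C20 bond).
2. The (Z)-alkenyl iodide comes from a C1–C10 epoxy aldehyde and the α-iodo ylide of a homoprenyl phosphonium salt (C10=C11).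
3. The epoxy aldehyde comes from Shi epoxidation of a (2E,6E)-diene, whose C5–C6 bond is made by a B-alkyl Suzuki–Miyaura union of fragment A (C1–C5 dienyl acetate) with fragment B (C6–C10 E-alkenyl iodide).
4. Fragment A comes from (2E)-3-methylpent-2-en-4-yn-1-ol, fragment B from pent-4-yn-1-ol by Zr-catalysed carboalumination, and fragment C (C11–C15 phosphonium salt) from cyclopropyl methyl ketone.

Assumption: the three starting materials and the D-fructose-derived Shi ketone (catalyst) are bought as such.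

## Route

Step 1
Reactants: 1 (2E)-3-methylpent-2-en-4-yn-1-ol
Product: 2 (2E)-3-methylpent-2-en-4-yn-1-yl acetate
Conditions: Ac2O, pyridine, DMAP (cat.), CH2Cl2, 0 → 23 °C
Reagents that add atoms: acetic anhydride, CC(=O)OC(C)=O
Why: DMAP-catalysed O-acylation of a primary allylic alcohol installs the acetate of the target at the outset, where it later also deactivates the C2=C3 alkene toward epoxidation.

Step 2
Reactants: 2 (2E)-3-methylpent-2-en-4-yn-1-yl acetate
Product: 3 (2E)-3-methylpenta-2,4-dien-1-yl acetate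
Conditions: H2 (1 atm), Pd/CaCO3 poisoned with Pb(OAc)2 (Lindlar catalyst), quinoline, hexane–EtOAc, 23 °C
Reagents that add atoms: none
Why: Lindlar semi-hydrogenation stops the terminal alkyne at the vinyl group and leaves the allylic acetate and the trisubstituted alkene alone, so the E geometry at C2=C3 is carried over from 1.

Step 3
Reactants: 4 pent-4-yn-1-ol
Product: 6 (4E)-5-iodo-4-methylpent-4-en-1-ol, via alkenylalane 5 (not isolated)
Conditions: AlMe3 (3 equiv), Cp2ZrCl2 (0.25 equiv), CH2Cl2, 0 → 23 °C; then I2, THF, −30 → 0 °C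
Reagents that add atoms: trimethylaluminium, C[Al](C)C; iodine, II
Why: Negishi zirconium-catalysed carboalumination adds Me–Al syn with aluminium at the alkyne terminus, and iodinolysis of the C–Al bond with retention gives the E iodide that fixes the later C6=C7 geometry.

Step 4
Reactants: 6 (4E)-5-iodo-4-methylpent-4-en-1-ol
Product: 7 tert-butyl{[(4E)-5-iodo-4-methylpent-4-en-1-yl]oxy}dimethylsilane
Conditions: TBSCl, imidazole, CH2Cl2, 0 → 23 °C
Reagents that add atoms: tert-butyldimethylsilyl chloride, CC(C)(C)[Si](C)(C)Cl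
Why: Routine silylation masks the primary C10 hydroxyl through the coupling and the epoxidation.

Step 5
Reactants: 3 (2E)-3-methylpenta-2,4-dien-1-yl acetate; 7 tert-butyl{[(4E)-5-iodo-4-methylpent-4-en-1-yl]oxy}dimethylsilane
Product: 9 (2E,6E)-10-[(tert-butyldimethylsilyl)oxy]-3,7-dimethyldeca-2,6-dien-1-yl acetate, via alkyl-9-BBN borane 8 (not isolated)
Conditions: 9-BBN (1.1 equiv), THF, 0 → 23 °C; then 7, PdCl2(dppf) (5 mol %), AsPh3 (5 mol %), K3PO4 (3 M aq.), DMF, 23 °C
Reagents that add atoms: none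
Why: In this B-alkyl Suzuki–Miyaura coupling, 9-BBN hydroborates only the terminal vinyl group of 3 at its CH2 end, and the primary alkylborane transfers to the alkenylpalladium iodide from 7 with retention of alkene geometry, forming C5–C6 and uniting fragments A and B.

Step 6
Reactants: 9 (2E,6E)-10-[(tert-butyldimethylsilyl)oxy]-3,7-dimethyldeca-2,6-dien-1-yl acetate
Product: 10 (2E)-5-[(2R,3R)-3-{3-[(tert-butyldimethylsilyl)oxy]propyl}-3-methyloxiran-2-yl]-3-methylpent-2-en-1-yl acetate
Conditions: D-fructose-derived Shi ketone (30 mol %), Oxone (2KHSO5·KHSO4·K2SO4), K2CO3, n-Bu4NHSO4, aq. Na2B4O7 buffer (pH 10.5), MeCN–CH2(OMe)2, 0 °C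
Reagents that add atoms: potassium peroxymonosulfate (active part of Oxone), [K+].[O-]S(=O)(=O)OO
Why: In the Shi asymmetric epoxidation the chiral dioxirane attacks the electron-rich C6=C7 alkene (C2=C3 is deactivated by its allylic acetate) through the spiro transition state that gives the (R,R) epoxide from E-trisubstituted alkenes, setting C6 (R, final) and C7 (R, to be inverted in step 13).

Step 7
Reactants: 10 (2E)-5-[(2R,3R)-3-{3-[(tert-butyldimethylsilyl)oxy]propyl}-3-methyloxiran-2-yl]-3-methylpent-2-en-1-yl acetate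
Product: 11 (2E)-5-[(2R,3R)-3-(3-hydroxypropyl)-3-methyloxiran-2-yl]-3-methylpent-2-en-1-yl acetate
Conditions: n-Bu4NF, AcOH (1:1), THF, 0 → 23 °C
Reagents that add atoms: none
Why: Buffered fluoride desilylation cleaves the primary TBS ether without touching the acetate or the oxirane and without the acidity that would cyclise the epoxy alcohol to a tetrahydrofuran.

Step 8
Reactants: 11 (2E)-5-[(2R,3R)-3-(3-hydroxypropyl)-3-methyloxiran-2-yl]-3-methylpent-2-en-1-yl acetate
Product: 12 (2E)-3-methyl-5-[(2R,3R)-3-methyl-3-(3-oxopropyl)oxiran-2-yl]pent-2-en-1-yl acetate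
Conditions: n-Pr4N[RuO4] (5 mol %), N-methylmorpholine N-oxide (1.5 equiv), 4 Å MS, CH2Cl2, 23 °C
Reagents that add atoms: none
Why: The Ley–Griffith oxidation is neutral, stops at the aldehyde and tolerates the oxirane, the acetate and both alkenes.

Step 9
Reactants: 13 cyclopropyl methyl ketone
Product: 14 2-cyclopropylpropan-2-ol
Conditions: MeMgBr, Et2O, 0 → 23 °C; aq. NH4Cl
Reagents that add atoms: methylmagnesium bromide, C[Mg]Br
Why: Grignard 1,2-addition to the ketone gives the tertiary cyclopropylcarbinol.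

Step 10
Reactants: 14 2-cyclopropylpropan-2-ol
Product: 15 5-bromo-2-methylpent-2-ene
Conditions: 48 % aq. HBr, 0 °C
Reagents that add atoms: hydrogen bromide, Br
Why: In the Julia cyclopropylcarbinyl-to-homoallyl rearrangement the tertiary cation is opened by bromide at a ring CH2, giving the homoprenyl bromide with its trisubstituted alkene.

Step 11
Reactants: 15 5-bromo-2-methylpent-2-ene
Product: 16 (4-methylpent-3-en-1-yl)triphenylphosphonium bromide
Conditions: PPh3, MeCN, reflux
Reagents that add atoms: triphenylphosphine, c1ccc(cc1)P(c1ccccc1)c1ccccc1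
Why: SN2 quaternisation of triphenylphosphine by the primary bromide gives the Wittig salt.

Step 12
Reactants: 16 (4-methylpent-3-en-1-yl)triphenylphosphonium bromide; 12 (2E)-3-methyl-5-[(2R,3R)-3-methyl-3-(3-oxopropyl)oxiran-2-yl]pent-2-en-1-yl acetate
Product: 20 (2E)-5-{(2R,3R)-3-[(3Z)-4-iodo-8-methylnona-3,7-dien-1-yl]-3-methyloxiran-2-yl}-3-methylpent-2-en-1-yl acetate, via phosphorus ylide 17 (not isolated), via α-iodophosphonium iodide 18 (not isolated), via α-iodo ylide 19 (not isolated)
Conditions: 16, NaN(SiMe3)2 (1.0 equiv), THF, 0 °C; I2 (1.0 equiv), −78 °C; NaN(SiMe3)2 (0.95 equiv), −78 → −20 °C; then 12, −78 → −20 °C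
Reagents that add atoms: iodine, II
Why: In this Stork–Zhao-type α-iodo Wittig olefination the unstabilised ylide is iodinated, deprotonated again, and reacts with the aldehyde under kinetic control to give the trisubstituted alkenyl iodide with iodine cis to the C9 chain (Z), the geometry ring closure needs.

Step 13
Reactants: 20 (2E)-5-{(2R,3R)-3-[(3Z)-4-iodo-8-methylnona-3,7-dien-1-yl]-3-methyloxiran-2-yl}-3-methylpent-2-en-1-yl acetate
Product: 22 (2E,6R)-6-hydroxy-3-methyl-6-[(2S)-2-methyl-6-(4-methylpent-3-en-1-yl)-7-oxo-2,3,4,7-tetrahydrooxepin-2-yl]hex-2-en-1-yl acetate (target), via Z-epoxy acid 21 (not isolated)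
Conditions: Pd(OAc)2 (5 mol %), dppf (6 mol %), CO (1 atm), H2O (10 equiv), i-Pr2NEt (1.5 equiv), THF, 40 °C; then aq. NaH2PO4 (pH 4) wash, CH2Cl2, CSA (10 mol %), 0 → 23 °C
Reagents that add atoms: carbon monoxide, [C-]#[O+]; water, O
Why: Proposed new method: a carbonylation-triggered, stereoinvertive 7-exo epoxide-opening lactonisation, in which zerovalent palladium inserts into the C–I bond, CO insertion and hydrolysis of the acylpalladium give the (Z)-acid 21 with its carboxyl held cis to the tether, and after iodide is washed out CSA activates the oxirane so that the carboxyl attacks the cation-stabilising quaternary C7 anti to the oxirane oxygen (7-exo preferred over 8-endo), closing ring A, inverting C7 to S and freeing the (6R) hydroxyl; the closest known reactions are Pd-catalysed hydroxycarbonylation of alkenyl iodides and the acid-promoted 5-exo or 6-exo lactonisation of epoxy acids with inversion, which has not been shown for a seven-membered ring onto a fully substituted oxirane carbon or as a one-flask sequence.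

## Compound list

1 | (2E)-3-methylpent-2-en-4-yn-1-ol | OC/C=C(\C)C#C | starting material
2 | (2E)-3-methylpent-2-en-4-yn-1-yl acetate | CC(=O)OC/C=C(\C)C#C | intermediate
3 | (2E)-3-methylpenta-2,4-dien-1-yl acetate | CC(=O)OC/C=C(\C)C=C | intermediate
4 | pent-4-yn-1-ol | C#CCCCO | starting material
5 | [(1E)-5-(dimethylalumanyloxy)-2-methylpent-1-en-1-yl]dimethylalumane | C[Al](C)OCCC/C(C)=C/[Al](C)C | intermediate
6 | (4E)-5-iodo-4-methylpent-4-en-1-ol | OCCC/C(C)=C/I | intermediate
7 | tert-butyl{[(4E)-5-iodo-4-methylpent-4-en-1-yl]oxy}dimethylsilane | CC(C)(C)[Si](C)(C)OCCC/C(C)=C/I | intermediate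
8 | (2E)-5-(9-borabicyclo[3.3.1]nonan-9-yl)-3-methylpent-2-en-1-yl acetate | CC(=O)OC/C=C(\C)CCB1C2CCCC1CCC2 | intermediate
9 | (2E,6E)-10-[(tert-butyldimethylsilyl)oxy]-3,7-dimethyldeca-2,6-dien-1-yl acetate | CC(=O)OC/C=C(\C)CC/C=C(\C)CCCO[Si](C)(C)C(C)(C)C | intermediate
10 | (2E)-5-[(2R,3R)-3-{3-[(tert-butyldimethylsilyl)oxy]propyl}-3-methyloxiran-2-yl]-3-methylpent-2-en-1-yl acetate | CC(=O)OC/C=C(\C)CC[C@H]1O[C@]1(C)CCCO[Si](C)(C)C(C)(C)C | intermediate
11 | (2E)-5-[(2R,3R)-3-(3-hydroxypropyl)-3-methyloxiran-2-yl]-3-methylpent-2-en-1-yl acetate | CC(=O)OC/C=C(\C)CC[C@H]1O[C@]1(C)CCCO | intermediate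
12 | (2E)-3-methyl-5-[(2R,3R)-3-methyl-3-(3-oxopropyl)oxiran-2-yl]pent-2-en-1-yl acetate | CC(=O)OC/C=C(\C)CC[C@H]1O[C@]1(C)CCC=O | intermediate
13 | cyclopropyl methyl ketone | CC(=O)C1CC1 | starting material
14 | 2-cyclopropylpropan-2-ol | CC(C)(O)C1CC1 | intermediate
15 | 5-bromo-2-methylpent-2-ene | CC(C)=CCCBr | intermediate
16 | (4-methylpent-3-en-1-yl)triphenylphosphonium bromide | CC(C)=CCC[P+](c1ccccc1)(c1ccccc1)c1ccccc1.[Br-] | intermediate
17 | (4-methylpent-3-en-1-ylidene)triphenylphosphorane | CC(C)=CCC=P(c1ccccc1)(c1ccccc1)c1ccccc1 | intermediate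
18 | (1-iodo-4-methylpent-3-en-1-yl)triphenylphosphonium iodide | CC(C)=CCC(I)[P+](c1ccccc1)(c1ccccc1)c1ccccc1.[I-] | intermediate
19 | (1-iodo-4-methylpent-3-en-1-ylidene)triphenylphosphorane | CC(C)=CCC(I)=P(c1ccccc1)(c1ccccc1)c1ccccc1 | intermediate
20 | (2E)-5-{(2R,3R)-3-[(3Z)-4-iodo-8-methylnona-3,7-dien-1-yl]-3-methyloxiran-2-yl}-3-methylpent-2-en-1-yl acetate | CC(=O)OC/C=C(\C)CC[C@H]1O[C@]1(C)CC/C=C(\I)CCC=C(C)C | intermediate
21 | (2Z)-5-{(2R,3R)-3-[(3E)-5-acetoxy-3-methylpent-3-en-1-yl]-2-methyloxiran-2-yl}-2-(4-methylpent-3-en-1-yl)pent-2-enoic acid | CC(=O)OC/C=C(\C)CC[C@H]1O[C@]1(C)CC/C=C(/CCC=C(C)C)C(=O)O | intermediate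
22 | (2E,6R)-6-hydroxy-3-methyl-6-[(2S)-2-methyl-6-(4-methylpent-3-en-1-yl)-7-oxo-2,3,4,7-tetrahydrooxepin-2-yl]hex-2-en-1-yl acetate | CC(=O)OC/C=C(\C)CC[C@@H](O)[C@]1(C)CCC=C(CCC=C(C)C)C(=O)O1 | target

## Step count and risks

Total step count: 13. Longest linear sequence: 8 (steps 3, 4, 5, 6, 7, 8, 12, 13; the branch through steps 1 and 2 is equally long; the fragment C branch is 5).

The three steps most likely to fail:

1. Step 13 (the proposed new step). The 7-exo opening may be slow and lose to Meinwald rearrangement or allylic alcohol formation; residual iodide may open the oxirane; zerovalent palladium may ionise the allylic acetate. The fallback uses known reaction types, sets out from 12 (with 15 for the reagent) and comes back at 22. Alkylation of tert-butyl [bis(2,2,2-trifluoroethoxy)phosphoryl]acetate with 15 (NaH, DMF) gives tert-butyl 2-[bis(2,2,2-trifluoroethoxy)phosphoryl]-6-methylhept-5-enoate F1. Still–Gennari olefination of 12 with it (KN(SiMe3)2, 18-crown-6, THF, −78 °C) gives tert-butyl (2Z)-5-{(2R,3R)-3-[(3E)-5-acetoxy-3-methylpent-3-en-1-yl]-2-methyloxiran-2-yl}-2-(4-methylpent-3-en-1-yl)pent-2-enoate F2. Treatment with BF3·OEt2 or CSA in CH2Cl2 then lets the ester carbonyl open the activated oxirane at C7 with inversion and loss of 2-methylpropene, the established tert-butyl-ester-terminated epoxide-opening lactonisation, to give 22 with the acetate untouched. This fallback replaces the carbonylation but still relies on the 7-exo opening.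

2. Step 12. α-Iodo ylides are thermally fragile, and yield or Z:E ratio can be poor. The fallback sets out from 12 and comes back at 22. Ramirez olefination (CBr4, PPh3, Et3N, CH2Cl2, 0 °C) gives (2E)-5-[(2R,3R)-3-(4,4-dibromobut-3-en-1-yl)-3-methyloxiran-2-yl]-3-methylpent-2-en-1-yl acetate F3. Trans-selective Negishi mono-alkylation with (4-methylpent-3-en-1-yl)zinc bromide (from 15, Zn, LiCl; PdCl2(DPEphos), THF) replaces the bromine trans to the chain and gives (2E)-5-{(2R,3R)-3-[(3Z)-4-bromo-8-methylnona-3,7-dien-1-yl]-3-methyloxiran-2-yl}-3-methylpent-2-en-1-yl acetate F4. F4 takes the place of 20 under the step 13 conditions at 60 °C and gives 22.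

3. Step 5. Hydroboration of the conjugated dienyl acetate may not be clean, and the allylic acetate may be hydrolysed by the aqueous base or ionised by zerovalent palladium. The fallback sets out from 7 and comes back at 9. Negishi coupling of 7 with [4-(trimethylsilyl)but-3-yn-1-yl]zinc bromide (from C-silylated 4-bromobut-1-yne; PdCl2(dppf), THF) gives tert-butyldimethyl{[(4E)-4-methyl-9-(trimethylsilyl)non-4-en-8-yn-1-yl]oxy}silane F5. K2CO3 in MeOH gives tert-butyldimethyl{[(4E)-4-methylnon-4-en-8-yn-1-yl]oxy}silane F6. A second Zr-catalysed carboalumination (AlMe3, Cp2ZrCl2), followed by n-BuLi and (CH2O)n, gives (2E,6E)-10-[(tert-butyldimethylsilyl)oxy]-3,7-dimethyldeca-2,6-dien-1-ol F7. Ac2O and pyridine then give 9.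

## Further compounds

F1 | step 13 | tert-butyl 2-[bis(2,2,2-trifluoroethoxy)phosphoryl]-6-methylhept-5-enoate | CC(C)=CCCC(C(=O)OC(C)(C)C)P(=O)(OCC(F)(F)F)OCC(F)(F)F
F2 | step 13 | tert-butyl (2Z)-5-{(2R,3R)-3-[(3E)-5-acetoxy-3-methylpent-3-en-1-yl]-2-methyloxiran-2-yl}-2-(4-methylpent-3-en-1-yl)pent-2-enoate | CC(=O)OC/C=C(\C)CC[C@H]1O[C@]1(C)CC/C=C(/CCC=C(C)C)C(=O)OC(C)(C)C
F3 | step 12 | (2E)-5-[(2R,3R)-3-(4,4-dibromobut-3-en-1-yl)-3-methyloxiran-2-yl]-3-methylpent-2-en-1-yl acetate | CC(=O)OC/C=C(\C)CC[C@H]1O[C@]1(C)CCC=C(Br)Br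
F4 | step 12 | (2E)-5-{(2R,3R)-3-[(3Z)-4-bromo-8-methylnona-3,7-dien-1-yl]-3-methyloxiran-2-yl}-3-methylpent-2-en-1-yl acetate | CC(=O)OC/C=C(\C)CC[C@H]1O[C@]1(C)CC/C=C(\Br)CCC=C(C)C
F5 | step 5 | tert-butyldimethyl{[(4E)-4-methyl-9-(trimethylsilyl)non-4-en-8-yn-1-yl]oxy}silane | C[Si](C)(C)C#CCC/C=C(\C)CCCO[Si](C)(C)C(C)(C)C
F6 | step 5 | tert-butyldimethyl{[(4E)-4-methylnon-4-en-8-yn-1-yl]oxy}silane | C#CCC/C=C(\C)CCCO[Si](C)(C)C(C)(C)C
F7 | step 5 | (2E,6E)-10-[(tert-butyldimethylsilyl)oxy]-3,7-dimethyldeca-2,6-dien-1-ol | OC/C=C(\C)CC/C=C(\C)CCCO[Si](C)(C)C(C)(C)C
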